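**Plan**

1. Retrosynthesis: cut the six O‑benzyl bonds, then take the C3 methylene out of the pyranone (bonds C2–C3 and C3–C4), which leaves a 2‑(iodomethyl)‑2‑phenylbenzofuran‑3(2H)‑one. Next cut the C6–CH2 bond to the tris‑aryl side chain, the C2–CH2I bond, the furanone acyl–aryl and O1–C2 bonds, and the C8–CH2 bond. The side chain is cut at its two aryl–CH2 bonds.
2. Forward: the phloroglucinol ring is bought. Ortho C‑benzylation places the C8 benzyl group next to the one free OH, which becomes O1. O‑alkylation and Friedel–Crafts acylation close the five‑membered furanone, C2 is quaternised with CH2I, and the side chain is joined at the last free ring carbon. A one‑carbon ring expansion then turns the furanone into the pyranone, and hydrogenolysis frees the six phenols.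
3. Enabling feature: C2 carries both the phenyl ring and the ring oxygen O1 and is joined to the C4 ketone through an unsubstituted CH2 (C3). A CH2 radical on C2 of the furanone can therefore shift the acyl carbon and leave a planar, benzylic, α‑oxygen‑stabilised radical at C2 of the new six‑membered ring.
4. Stereochemistry: the only stereocentre (C2, S) is created in the ring expansion by H‑atom transfer from a homochiral thiol to that radical. Both enantiomers of the racemic precursor converge on it, and only neutral hydrogenolysis follows.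

Key step: step 12

Assumption: the facial sense of H delivery by a given homochiral thiol cannot be predicted. The named D‑mannose‑derived thiol is taken to give the (S) product; if it gives (R), a thiol of opposite sense (for example a D‑cysteine peptide thiol) replaces it.

**Route**

Step 1
Reactants: 1 3,5‑bis(benzyloxy)phenol; 2 2‑(benzyloxy)benzyl bromide
Product: 3 3,5‑bis(benzyloxy)‑2‑[2‑(benzyloxy)benzyl]phenol
Conditions: NaH (1.0 equiv to 1), toluene, rt; then 2 (0.8 equiv), 90 °C
Reagents that add atoms: none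
Why: Claisen‑type ortho C‑benzylation of a sodium phenoxide in a non‑dissociating solvent, where the tight ion pair steers the benzyl halide to the ring carbon between the phenoxide oxygen and an OBn group; excess 1 limits double alkylation.

Step 2
Reactants: 3 3,5‑bis(benzyloxy)‑2‑[2‑(benzyloxy)benzyl]phenol; 4 methyl 2‑bromo‑2‑phenylacetate (racemic)
Product: 6 2‑{3,5‑bis(benzyloxy)‑2‑[2‑(benzyloxy)benzyl]phenoxy}‑2‑phenylacetic acid (racemic), via methyl ester 5 (not isolated)
Conditions: K2CO3, DMF, rt; then aq. LiOH, THF, rt; aq. HCl work‑up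
Reagents that add atoms: lithium hydroxide, [Li+].[OH-]
Why: Williamson O‑alkylation of the single free phenol by an activated secondary benzylic α‑bromo ester, then saponification in the same flask; this fixes the oxygen next to the new benzyl group as the future ring oxygen.

Step 3
Reactants: 6 2‑{3,5‑bis(benzyloxy)‑2‑[2‑(benzyloxy)benzyl]phenoxy}‑2‑phenylacetic acid
Product: 8 4,6‑bis(benzyloxy)‑7‑[2‑(benzyloxy)benzyl]‑2‑phenyl‑1‑benzofuran‑3(2H)‑one (racemic), via mixed trifluoroacetic anhydride 7 (not isolated)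
Conditions: TFAA (3 equiv), CH2Cl2, 0 °C to rt; aq. NaHCO3 work‑up
Reagents that add atoms: none
Why: intramolecular Friedel–Crafts acylation through the mixed anhydride; the only carbon within reach is the free position ortho to the ether oxygen on the trioxygenated ring, so the five‑membered furanone closes there.

Step 4
Reactants: 8 4,6‑bis(benzyloxy)‑7‑[2‑(benzyloxy)benzyl]‑2‑phenyl‑1‑benzofuran‑3(2H)‑one
Product: 9 4,6‑bis(benzyloxy)‑7‑[2‑(benzyloxy)benzyl]‑2‑(iodomethyl)‑2‑phenyl‑1‑benzofuran‑3(2H)‑one (racemic)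
Conditions: NaH (1.1 equiv), DMF, 0 °C, Ar; CH2I2 (5 equiv), rt
Reagents that add atoms: diiodomethane, ICI
Why: C‑alkylation of the soft, stabilised 2‑aryl‑benzofuranone enolate with excess diiodomethane (α‑halomethylation of a stabilised enolate) should give the quaternary C2; the neopentyl‑type iodide does not react further.

Step 5
Reactants: 10 2,6‑dibromophenol
Product: 11 2‑(benzyloxy)‑1,3‑dibromobenzene
Conditions: BnBr, K2CO3, DMF, rt
Reagents that add atoms: benzyl bromide, BrCc1ccccc1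
Why: Williamson ether synthesis on an acidic, unhindered phenoxide.

Step 6
Reactants: 11 2‑(benzyloxy)‑1,3‑dibromobenzene; 12 2‑(benzyloxy)benzaldehyde
Product: 14 [2‑(benzyloxy)‑3‑bromophenyl][2‑(benzyloxy)phenyl]methanol (racemic), via aryllithium 13 (not isolated)
Conditions: n‑BuLi (1.0 equiv), THF, −78 °C; then 12, −78 °C; aq. NH4Cl
Reagents that add atoms: none
Why: selective mono bromine–lithium exchange of a 1,3‑dibromoarene at low temperature, then 1,2‑addition to the aldehyde; the carbinol centre is removed in step 9.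

Step 7
Reactants: 15 methyl 5‑formyl‑2‑hydroxybenzoate
Product: 16 methyl 2‑(benzyloxy)‑5‑formylbenzoate
Conditions: BnBr, K2CO3, DMF, 50 °C
Reagents that add atoms: benzyl bromide, BrCc1ccccc1
Why: Williamson benzylation of the salicylate phenol; aldehyde and ester are inert to carbonate.

Step 8
Reactants: 14 [2‑(benzyloxy)‑3‑bromophenyl][2‑(benzyloxy)phenyl]methanol; 16 methyl 2‑(benzyloxy)‑5‑formylbenzoate
Product: 18 methyl 2‑(benzyloxy)‑5‑{[2‑(benzyloxy)‑3‑{[2‑(benzyloxy)phenyl](hydroxy)methyl}phenyl](hydroxy)methyl}benzoate (diastereomer mixture), via dilithio species 17 (not isolated)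
Conditions: n‑BuLi (2.1 equiv), THF, −78 °C; then 16, −78 °C; aq. NH4Cl
Reagents that add atoms: none
Why: O‑deprotonation and bromine–lithium exchange, then chemoselective addition of the aryllithium to the aldehyde in the presence of the hindered methyl ester at −78 °C; both carbinol centres are removed in step 9.

Step 9
Reactants: 18 diol ester
Product: 19 methyl 2‑(benzyloxy)‑5‑{2‑(benzyloxy)‑3‑[2‑(benzyloxy)benzyl]benzyl}benzoate
Conditions: Et3SiH (6 equiv), TFA (10 equiv), CH2Cl2, 0 °C to rt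
Reagents that add atoms: none
Why: ionic hydrogenation; both doubly benzylic, alkoxy‑stabilised carbinols ionise in TFA and are trapped by silane hydride, while the ester and benzyl ethers are inert.

Step 10
Reactants: 19 methyl 2‑(benzyloxy)‑5‑{2‑(benzyloxy)‑3‑[2‑(benzyloxy)benzyl]benzyl}benzoate
Product: 20 (2‑(benzyloxy)‑5‑{2‑(benzyloxy)‑3‑[2‑(benzyloxy)benzyl]benzyl}phenyl)methanol
Conditions: LiAlH4, THF, 0 °C
Reagents that add atoms: none
Why: hydride reduction of the aryl ester to the benzylic alcohol; no other reducible group is present.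

Step 11
Reactants: 9 iodomethyl benzofuranone; 20 side‑chain benzylic alcohol
Product: 21 4,6‑bis(benzyloxy)‑7‑[2‑(benzyloxy)benzyl]‑5‑[2‑(benzyloxy)‑5‑{2‑(benzyloxy)‑3‑[2‑(benzyloxy)benzyl]benzyl}benzyl]‑2‑(iodomethyl)‑2‑phenyl‑1‑benzofuran‑3(2H)‑one (racemic)
Conditions: Bi(OTf)3 (5 mol %), CH2Cl2, 0 °C to rt, slow addition of 20 to 9 (1.2 equiv)
Reagents that add atoms: none
Why: Lewis‑acid‑catalysed Friedel–Crafts benzylation with a benzylic alcohol; the ortho‑alkoxybenzyl cation should attack the one unsubstituted carbon of the trioxygenated ring (C5), which is far more nucleophilic than the mono‑alkoxy rings, and the quaternary C2 of 9 leaves no enol to compete.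

Step 12
Reactants: 21 fully substituted 2‑(iodomethyl)‑2‑phenylbenzofuranone
Product: 22 (2S)‑5,7‑bis(benzyloxy)‑8‑[2‑(benzyloxy)benzyl]‑6‑[2‑(benzyloxy)‑5‑{2‑(benzyloxy)‑3‑[2‑(benzyloxy)benzyl]benzyl}benzyl]‑2‑phenylchroman‑4‑one
Conditions: Ph3SiH (2 equiv), 2,3,4,6‑tetra‑O‑acetyl‑1‑thio‑β‑D‑mannopyranose (5 mol %), V‑70 azo initiator (10 mol %), 1,4‑dioxane (0.01 M), 35 °C
Reagents that add atoms: none
Why: Proposed new method: a silyl radical abstracts iodine from the CH2I group, the primary radical adds to the C3 ketone carbon, and the cyclopropyloxy radical opens by β‑scission of the old C2–C3 bond, so the methylene ends up between C2 and the carbonyl (Dowd–Beckwith 1,2‑acyl shift, furanone to pyranone); the thiol then transfers H to the planar C2 radical and Ph3SiH returns the thiyl radical to thiol. The closest known reaction types are the Dowd–Beckwith one‑carbon ring expansion of α‑halomethyl cyclic ketones and thiol‑catalysed (polarity‑reversal) silane reductions in which a homochiral thiol delivers H enantioselectively to a prochiral carbon radical; their combination on an α‑aryloxy benzylic radical is new. The six‑membered ring forms by 3‑exo‑trig closure to a bicyclo[3.1.0] alkoxy radical followed by fragmentation of the shared bond, not by a direct cyclisation. The new stereocentre C2 is set under catalyst control in the H‑transfer step, both enantiomers of racemic 21 converging on the same radical, and the thiol should be the only competent H donor because Ph3SiH reacts very slowly with a stabilised benzylic radical. The step needs acyl migration to outrun direct reduction of the primary radical and the 1,2‑phenyl (neophyl) shift, which the aryl‑ketone acceptor, the benzylic α‑oxy stabilisation of the product radical, high dilution and low thiol loading should secure. It also needs the thiyl radical not to re‑abstract the C2–H of 22, which the excess of silane should ensure.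

Step 13
Reactants: 22 (2S)‑flavanone hexabenzyl ether
Product: 23 (2S)‑5,7‑dihydroxy‑8‑(2‑hydroxybenzyl)‑6‑{2‑hydroxy‑5‑[2‑hydroxy‑3‑(2‑hydroxybenzyl)benzyl]benzyl}‑2‑phenylchroman‑4‑one (CNP0107650.1)
Conditions: H2 (1 atm), 10% Pd/C, EtOAc–MeOH, rt, stopped when debenzylation is complete
Reagents that add atoms: none
Why: hydrogenolysis of six aryl benzyl ethers under neutral conditions; the ring C2–O1 bond and the diarylmethane CH2 groups should survive these mild conditions and C2 is not epimerised.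

**Compound list**

1 | 3,5‑bis(benzyloxy)phenol | Oc1cc(OCc2ccccc2)cc(OCc2ccccc2)c1 | starting material
2 | 2‑(benzyloxy)benzyl bromide | BrCc1ccccc1OCc1ccccc1 | starting material
3 | 3,5‑bis(benzyloxy)‑2‑[2‑(benzyloxy)benzyl]phenol | Oc1cc(OCc2ccccc2)cc(OCc2ccccc2)c1Cc1ccccc1OCc1ccccc1 | intermediate
4 | methyl 2‑bromo‑2‑phenylacetate (racemic) | COC(=O)C(Br)c1ccccc1 | starting material
5 | methyl 2‑{3,5‑bis(benzyloxy)‑2‑[2‑(benzyloxy)benzyl]phenoxy}‑2‑phenylacetate (racemic, not isolated) | COC(=O)C(Oc1cc(OCc2ccccc2)cc(OCc2ccccc2)c1Cc1ccccc1OCc1ccccc1)c1ccccc1 | intermediate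
6 | 2‑{3,5‑bis(benzyloxy)‑2‑[2‑(benzyloxy)benzyl]phenoxy}‑2‑phenylacetic acid (racemic) | OC(=O)C(Oc1cc(OCc2ccccc2)cc(OCc2ccccc2)c1Cc1ccccc1OCc1ccccc1)c1ccccc1 | intermediate
7 | mixed anhydride of 6 with trifluoroacetic acid (not isolated) | O=C(OC(=O)C(F)(F)F)C(Oc1cc(OCc2ccccc2)cc(OCc2ccccc2)c1Cc1ccccc1OCc1ccccc1)c1ccccc1 | intermediate
8 | 4,6‑bis(benzyloxy)‑7‑[2‑(benzyloxy)benzyl]‑2‑phenyl‑1‑benzofuran‑3(2H)‑one (racemic) | O=C1C(c2ccccc2)Oc2c(Cc3ccccc3OCc3ccccc3)c(OCc3ccccc3)cc(OCc3ccccc3)c21 | intermediate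
9 | 4,6‑bis(benzyloxy)‑7‑[2‑(benzyloxy)benzyl]‑2‑(iodomethyl)‑2‑phenyl‑1‑benzofuran‑3(2H)‑one (racemic) | O=C1C(CI)(c2ccccc2)Oc2c(Cc3ccccc3OCc3ccccc3)c(OCc3ccccc3)cc(OCc3ccccc3)c21 | intermediate
10 | 2,6‑dibromophenol | Oc1c(Br)cccc1Br | starting material
11 | 2‑(benzyloxy)‑1,3‑dibromobenzene | Brc1cccc(Br)c1OCc1ccccc1 | intermediate
12 | 2‑(benzyloxy)benzaldehyde | O=Cc1ccccc1OCc1ccccc1 | starting material
13 | [2‑(benzyloxy)‑3‑bromophenyl]lithium (not isolated) | [Li]c1cccc(Br)c1OCc1ccccc1 | intermediate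
14 | [2‑(benzyloxy)‑3‑bromophenyl][2‑(benzyloxy)phenyl]methanol (racemic) | OC(c1ccccc1OCc1ccccc1)c1cccc(Br)c1OCc1ccccc1 | intermediate
15 | methyl 5‑formyl‑2‑hydroxybenzoate | COC(=O)c1cc(C=O)ccc1O | starting material
16 | methyl 2‑(benzyloxy)‑5‑formylbenzoate | COC(=O)c1cc(C=O)ccc1OCc1ccccc1 | intermediate
17 | lithium alkoxide/aryllithium from 14 (not isolated) | [Li]OC(c1ccccc1OCc1ccccc1)c1cccc([Li])c1OCc1ccccc1 | intermediate
18 | methyl 2‑(benzyloxy)‑5‑{[2‑(benzyloxy)‑3‑{[2‑(benzyloxy)phenyl](hydroxy)methyl}phenyl](hydroxy)methyl}benzoate (diastereomer mixture) | COC(=O)c1cc(C(O)c2cccc(C(O)c3ccccc3OCc3ccccc3)c2OCc2ccccc2)ccc1OCc1ccccc1 | intermediate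
19 | methyl 2‑(benzyloxy)‑5‑{2‑(benzyloxy)‑3‑[2‑(benzyloxy)benzyl]benzyl}benzoate | COC(=O)c1cc(Cc2cccc(Cc3ccccc3OCc3ccccc3)c2OCc2ccccc2)ccc1OCc1ccccc1 | intermediate
20 | (2‑(benzyloxy)‑5‑{2‑(benzyloxy)‑3‑[2‑(benzyloxy)benzyl]benzyl}phenyl)methanol | OCc1cc(Cc2cccc(Cc3ccccc3OCc3ccccc3)c2OCc2ccccc2)ccc1OCc1ccccc1 | intermediate
21 | 4,6‑bis(benzyloxy)‑7‑[2‑(benzyloxy)benzyl]‑5‑[2‑(benzyloxy)‑5‑{2‑(benzyloxy)‑3‑[2‑(benzyloxy)benzyl]benzyl}benzyl]‑2‑(iodomethyl)‑2‑phenyl‑1‑benzofuran‑3(2H)‑one (racemic) | O=C1C(CI)(c2ccccc2)Oc2c(Cc3ccccc3OCc3ccccc3)c(OCc3ccccc3)c(Cc3cc(Cc4cccc(Cc5ccccc5OCc5ccccc5)c4OCc4ccccc4)ccc3OCc3ccccc3)c(OCc3ccccc3)c21 | intermediate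
22 | (2S)‑5,7‑bis(benzyloxy)‑8‑[2‑(benzyloxy)benzyl]‑6‑[2‑(benzyloxy)‑5‑{2‑(benzyloxy)‑3‑[2‑(benzyloxy)benzyl]benzyl}benzyl]‑2‑phenylchroman‑4‑one | O=C1C[C@@H](c2ccccc2)Oc2c(Cc3ccccc3OCc3ccccc3)c(OCc3ccccc3)c(Cc3cc(Cc4cccc(Cc5ccccc5OCc5ccccc5)c4OCc4ccccc4)ccc3OCc3ccccc3)c(OCc3ccccc3)c21 | intermediate
23 | (2S)‑5,7‑dihydroxy‑8‑(2‑hydroxybenzyl)‑6‑{2‑hydroxy‑5‑[2‑hydroxy‑3‑(2‑hydroxybenzyl)benzyl]benzyl}‑2‑phenylchroman‑4‑one | O=C1C[C@@H](c2ccccc2)Oc2c(Cc3ccccc3O)c(O)c(Cc3cc(Cc4cccc(Cc5ccccc5O)c4O)ccc3O)c(O)c21 | target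

**Summary**

Total step count: 13.
Longest linear sequence: 8 steps (steps 5, 6, 8, 9, 10, 11, 12, 13, from 2,6‑dibromophenol).

Steps most likely to fail:

Step 12 (Proposed new method). The primary radical may be reduced before the acyl shift, the thiol may discriminate the two faces of the C2 radical poorly, or reversible H abstraction at C2 may erode the enantiomeric purity. The fallback sets out from 21 and comes back at 22. A classical tin‑hydride Dowd–Beckwith ring expansion (Bu3SnH by slow addition, AIBN, benzene, 80 °C) should give the racemic flavanone hexabenzyl ether F1. Preparative supercritical‑fluid chromatography on a polysaccharide chiral stationary phase then separates 22 from the (2R)‑enantiomer F2, which is racemised back to F1 with catalytic base (NaOAc, EtOH–THF, reflux, reversible oxa‑Michael ring opening) and recycled.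

Step 11. The benzylic cation may attack the mono‑alkoxy rings of either partner (oligomerisation), an ortho benzyl ether may be lost through quinone‑methide formation, or the flanked C5 may react too slowly. The fallback sets out from 9 and 20 and comes back at 21. NBS (MeCN, 0 °C) should brominate the only free position of the trioxygenated ring of 9 to give the 5‑bromo ketone F3. Alcohol 20 is converted with PBr3 (CH2Cl2, 0 °C) into the side‑chain benzyl bromide F4, and zinc dust with LiCl in THF turns this into the benzylzinc bromide F5. Negishi coupling of F3 with F5 (Pd(OAc)2, SPhos, THF, rt to 50 °C) gives 21.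

Step 1. The ambident phenoxide may be benzylated on oxygen or at the para carbon, or alkylated twice. The fallback sets out from 1 and comes back at 3. Magnesium‑mediated ortho‑formylation (MgCl2, Et3N, paraformaldehyde, MeCN, reflux) should give 2,4‑bis(benzyloxy)‑6‑hydroxybenzaldehyde F6. Addition of commercial [2‑(benzyloxy)phenyl]magnesium bromide (2.2 equiv, THF, 0 °C) gives the ortho‑hydroxy benzhydrol F7, and ionic hydrogenation (Et3SiH, TFA, CH2Cl2, 0 °C) gives 3.

**Further compounds**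

F1 | step 12 | racemic 5,7‑bis(benzyloxy)‑8‑[2‑(benzyloxy)benzyl]‑6‑[2‑(benzyloxy)‑5‑{2‑(benzyloxy)‑3‑[2‑(benzyloxy)benzyl]benzyl}benzyl]‑2‑phenylchroman‑4‑one | O=C1CC(c2ccccc2)Oc2c(Cc3ccccc3OCc3ccccc3)c(OCc3ccccc3)c(Cc3cc(Cc4cccc(Cc5ccccc5OCc5ccccc5)c4OCc4ccccc4)ccc3OCc3ccccc3)c(OCc3ccccc3)c21
F2 | step 12 | (2R)‑enantiomer of 22 | O=C1C[C@H](c2ccccc2)Oc2c(Cc3ccccc3OCc3ccccc3)c(OCc3ccccc3)c(Cc3cc(Cc4cccc(Cc5ccccc5OCc5ccccc5)c4OCc4ccccc4)ccc3OCc3ccccc3)c(OCc3ccccc3)c21
F3 | step 11 | 4,6‑bis(benzyloxy)‑7‑[2‑(benzyloxy)benzyl]‑5‑bromo‑2‑(iodomethyl)‑2‑phenyl‑1‑benzofuran‑3(2H)‑one (racemic) | O=C1C(CI)(c2ccccc2)Oc2c(Cc3ccccc3OCc3ccccc3)c(OCc3ccccc3)c(Br)c(OCc3ccccc3)c21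
F4 | step 11 | 1‑(benzyloxy)‑4‑{2‑(benzyloxy)‑3‑[2‑(benzyloxy)benzyl]benzyl}‑2‑(bromomethyl)benzene | BrCc1cc(Cc2cccc(Cc3ccccc3OCc3ccccc3)c2OCc2ccccc2)ccc1OCc1ccccc1
F5 | step 11 | (2‑(benzyloxy)‑5‑{2‑(benzyloxy)‑3‑[2‑(benzyloxy)benzyl]benzyl}benzyl)zinc bromide | Br[Zn]Cc1cc(Cc2cccc(Cc3ccccc3OCc3ccccc3)c2OCc2ccccc2)ccc1OCc1ccccc1
F6 | step 1 | 2,4‑bis(benzyloxy)‑6‑hydroxybenzaldehyde | O=Cc1c(O)cc(OCc2ccccc2)cc1OCc1ccccc1
F7 | step 1 | 3,5‑bis(benzyloxy)‑2‑{[2‑(benzyloxy)phenyl](hydroxy)methyl}phenol (racemic) | OC(c1ccccc1OCc1ccccc1)c1c(O)cc(OCc2ccccc2)cc1OCc1ccccc1
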